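**Plan**

- Retrosynthesis (after removal of 17 benzyl ethers) cuts, in this order: C4–C4a of the middle pyran ring; C4(middle)–C8(bottom); O1–C2(middle); C4(top)–C8(middle A ring).
- Forward: the top catechin unit is C4-arylated by 3,5-bis(benzyloxy)phenol (the future middle A ring). The phenol oxygen then opens a Sharpless epoxide (O1–C2 and the C2–C3–C4 chain). The chain end is oxidised to an aldehyde, which takes up 8-lithio-gallocatechin. The middle pyran ring is the only ring built and is closed last.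
- Enabling feature: C4 of the middle unit lies between two phloroglucinol-type rings. As a cation it is stabilised by O1, O5 and O7 of the bottom A ring (ortho, para, ortho to C8). C4a of the middle A ring is ortho/para to its three oxygens, is the only free position ortho to O1 (C8 carries the top unit), and sits six atoms away through O1–C2–C3.
- Stereochemistry: C2/C3 of the top and bottom units come from (+)-catechin and (+)-gallocatechin. C3 of the middle unit comes from Sharpless epoxidation, and C2 from SN2 inversion on epoxide opening. Both C4 centres arise by substrate control (bond formation anti to the 3-benzyloxy group, 3,4-trans).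

Key step: step 15

Remark: the C4 centre of 3 and the carbinol centre of 20 are carried as epimer mixtures, because each becomes a planar cation in the following step; their SMILES leave that centre open. Compounds 1, 4, 6, 7 and 16 are taken as commercial.

**Step 1**
Reactants: 1 (+)-catechin
Product: 2 3,5,7,3',4'-penta-O-benzyl-(+)-catechin
Conditions: BnBr (6 equiv), NaH (5.5 equiv), DMF, −20 °C → rt
Reagents that add atoms: benzyl bromide, BrCc1ccccc1
Why: Williamson etherification of the four phenols and the C3 alcohol; no stereocentre is touched.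

**Step 2**
Reactants: 2 penta-O-benzylcatechin
Product: 3 4-(2-ethoxyethoxy)-penta-O-benzylcatechin (C4 epimers)
Conditions: DDQ (2 equiv), 2-ethoxyethanol (5 equiv), CH2Cl2, rt
Reagents that add atoms: 2-ethoxyethanol, CCOCCO
Why: DDQ benzylic oxidation, in which hydride abstraction from C4 (activated by the 5,7-dioxygenated A ring) gives the flavan-4-yl cation that the alcohol traps; the C4 configuration is irrelevant because the centre is ionised again in step 3.

**Step 3**
Reactants: 3 4-(2-ethoxyethoxy)-penta-O-benzylcatechin; 4 3,5-bis(benzyloxy)phenol (3 equiv)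
Product: 5 penta-O-benzylcatechin-(4α→2)-[3,5-bis(benzyloxy)phenol], 2,3-trans-3,4-trans
Conditions: TMSOTf (0.1 equiv), CH2Cl2, −78 °C
Reagents that add atoms: none
Why: Friedel–Crafts alkylation by the flavan-4-yl cation, with attack anti to the 3-benzyloxy group setting C4 as 4α (3,4-trans); the ring position between OH and OBn should be preferred because it is less hindered than the position between two OBn groups, in line with the known ortho C-alkylation of this phenol by stabilised allylic cations, and the excess of 4 limits double alkylation.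

**Step 4**
Reactants: 6 3,4,5-tris(benzyloxy)benzaldehyde; 7 triethyl phosphonoacetate
Product: 8 ethyl (E)-3-[3,4,5-tris(benzyloxy)phenyl]acrylate
Conditions: NaH, THF, 0 °C → rt
Reagents that add atoms: none
Why: Horner–Wadsworth–Emmons olefination, which is reliably E-selective with stabilised phosphonates and aryl aldehydes.

**Step 5**
Reactants: 8 ethyl (E)-cinnamate
Product: 9 (E)-3-[3,4,5-tris(benzyloxy)phenyl]prop-2-en-1-ol
Conditions: DIBAL-H (2.5 equiv), CH2Cl2, −78 → 0 °C; Rochelle salt work-up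
Reagents that add atoms: none
Why: DIBAL-H 1,2-reduction of an enoate to the allylic alcohol with retention of the E geometry.

**Step 6**
Reactants: 9 (E)-allylic alcohol
Product: 10 [(2S,3S)-3-[3,4,5-tris(benzyloxy)phenyl]oxiran-2-yl]methanol
Conditions: Ti(OiPr)4 (10 mol %), L-(+)-DIPT (12 mol %), t-BuOOH (2 equiv), 4 Å MS, CH2Cl2, −20 °C
Reagents that add atoms: tert-butyl hydroperoxide, CC(C)(C)OO
Why: Sharpless asymmetric epoxidation, in which L-(+)-tartrate delivers oxygen to the face of an (E)-3-arylallyl alcohol that gives the (2S,3S)-epoxide; this sets the future C3 of the middle unit.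

**Step 7**
Reactants: 5 top-unit phenol; 10 (2S,3S)-epoxy alcohol (1.5 equiv)
Product: 11 (2S,3R)-3-aryloxy-3-[3,4,5-tris(benzyloxy)phenyl]propane-1,2-diol (aryloxy = O-linked residue of 5)
Conditions: aq NaOH (1.5 equiv), Bu4NBr (10 mol %), toluene/H2O, 70 °C
Reagents that add atoms: none
Why: SN2 opening of the trans-3-arylglycidol by the phenoxide at the benzylic carbon (the known C3 selectivity of phenoxide openings of 3-arylglycidols), which proceeds with inversion and sets the future C2 of the middle unit as R while C3 is retained, giving the erythro pattern needed for a 2,3-trans flavan.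

**Step 8**
Reactants: 11 diol
Product: 12 1-O-TBDPS ether of 11
Conditions: TBDPSCl (1.1 equiv), imidazole, DMF, 0 °C
Reagents that add atoms: tert-butyl(chloro)diphenylsilane, CC(C)(C)[Si](Cl)(c1ccccc1)c1ccccc1
Why: selective silylation of the primary hydroxyl by the bulky silyl chloride.

**Step 9**
Reactants: 12 primary silyl ether
Product: 13 2-O-benzyl-1-O-TBDPS ether
Conditions: NaH, BnBr, Bu4NI (cat.), THF/DMF, 0 °C → rt
Reagents that add atoms: benzyl bromide, BrCc1ccccc1
Why: Williamson benzylation of the remaining secondary alcohol; the TBDPS group resists 1,2-silyl migration under these conditions.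

**Step 10**
Reactants: 13 benzyl silyl diether
Product: 14 (2S,3R)-2-(benzyloxy)-3-aryloxy-3-[3,4,5-tris(benzyloxy)phenyl]propan-1-ol
Conditions: TBAF, THF, 0 °C → rt
Reagents that add atoms: none
Why: fluoride-induced desilylation, which leaves benzyl and aryl ethers untouched.

**Step 11**
Reactants: 14 primary alcohol
Product: 15 (2R,3R)-2-(benzyloxy)-3-aryloxy-3-[3,4,5-tris(benzyloxy)phenyl]propanal
Conditions: Dess–Martin periodinane, NaHCO3, CH2Cl2, 0 °C → rt
Reagents that add atoms: none
Why: Dess–Martin oxidation, a buffered, near-neutral method that should give the α-alkoxy aldehyde without epimerisation or β-elimination.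

**Step 12**
Reactants: 16 (+)-gallocatechin
Product: 17 3,5,7,3',4',5'-hexa-O-benzyl-(+)-gallocatechin
Conditions: BnBr (7 equiv), NaH (6.5 equiv), DMF, −20 °C → rt
Reagents that add atoms: benzyl bromide, BrCc1ccccc1
Why: Williamson per-O-benzylation; the low temperature guards against base-induced C2 epimerisation.

**Step 13**
Reactants: 17 hexa-O-benzylgallocatechin
Product: 18 8-bromo-hexa-O-benzylgallocatechin
Conditions: NBS (1.0 equiv), CH2Cl2, −78 → 0 °C
Reagents that add atoms: N-bromosuccinimide, O=C1CCC(=O)N1Br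
Why: electrophilic aromatic bromination, which in benzylated flavan-3-ols goes to C8 of the phloroglucinol-type A ring, far more reactive than the pyrogallol-type B ring.

**Step 14**
Reactants: 18 8-bromo-hexa-O-benzylgallocatechin (1.3 equiv); 15 aldehyde
Product: 20 carbinol (C4–C8 linked, carbinol epimers), via 8-lithio-hexa-O-benzylgallocatechin 19 (not isolated)
Conditions: n-BuLi (1.3 equiv), THF, −78 °C; then 15, −78 °C; H2O
Reagents that add atoms: none
Why: bromine–lithium exchange followed by 1,2-addition of the aryllithium to the aldehyde fixes the interflavan C4–C8 bond with unambiguous regiochemistry; the new carbinol configuration is irrelevant because the centre is ionised in step 15.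

**Step 15**
Reactants: 20 carbinol
Product: 21 heptadeca-O-benzyl derivative of the target
Conditions: BF3·OEt2 (0.2 equiv), 4 Å MS, CH2Cl2 (0.005 M), −78 → −30 °C
Reagents that add atoms: none
Why: BF3 ionises the carbinol to a benzylic cation that is a quinone-methide-type ion delocalised onto O1, O5 and O7 of the bottom A ring, and C4a of the middle A ring attacks it in an intramolecular Friedel–Crafts alkylation, followed by loss of the C4a proton. The closest known reaction types are the acid-catalysed cyclisation of 3-aryloxy-1-arylpropan-1-ols to 4-arylchromans and the flavan-4-yl cation/arene coupling used for interflavan bonds, here with the cation placed on the partner ring. The pyran ring closes in a six-membered mode in which the attacked arene bond C4a=C8a becomes endocyclic and the cationic carbon is exocyclic to its own aryl ring (6-endo in the arene), through a chair-like transition state. The new stereocentre C4 is controlled by C3: allylic 1,3-strain with the 2,6-dioxygenated bottom ring keeps H3 in the plane of the cation, so the tethered arene adds from the C2 side, anti to the 3-benzyloxy group, with the 2-aryl and 3-benzyloxy groups equatorial, which places H3 and H4 anti (3,4-trans, 4α). The step needs chemoselective ionisation, secured because the trioxygenated benzyl carbinol ionises far more readily than the O1–C2 benzylic aryl ether or the top interflavan bond under catalytic acid at low temperature, and site-selective capture, secured because C4a is the only free position ortho to O1, ring B is a much weaker nucleophile that could only give a strained indane, and high dilution suppresses intermolecular capture.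

**Step 16**
Reactants: 21 perbenzylated trimer
Product: 22 target
Conditions: H2 (1 atm), 20% Pd(OH)2/C, THF/MeOH/H2O, rt
Reagents that add atoms: none
Why: global hydrogenolysis of the 17 benzyl ethers over Pearlman's catalyst under neutral conditions, which should leave the interflavan bonds and all stereocentres untouched.

**Compound list**

1 | (+)-catechin, (2R,3S) | Oc1cc(O)c2c(c1)O[C@H](c1ccc(O)c(O)c1)[C@@H](O)C2 | starting material
2 | 3,5,7,3',4'-penta-O-benzyl-(+)-catechin | c9ccccc9COc1cc(OCc9ccccc9)c2c(c1)O[C@H](c1ccc(OCc9ccccc9)c(OCc9ccccc9)c1)[C@@H](OCc9ccccc9)C2 | intermediate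
3 | 4-(2-ethoxyethoxy)-penta-O-benzylcatechin (C4 epimers) | c9ccccc9COc1cc(OCc9ccccc9)c2c(c1)O[C@H](c1ccc(OCc9ccccc9)c(OCc9ccccc9)c1)[C@@H](OCc9ccccc9)C2OCCOCC | intermediate
4 | 3,5-bis(benzyloxy)phenol | Oc1cc(OCc9ccccc9)cc(OCc9ccccc9)c1 | starting material
5 | 2-[(2R,3S,4α)-penta-O-benzylcatechin-4-yl]-3,5-bis(benzyloxy)phenol (2,3-trans-3,4-trans) | c9ccccc9COc1cc(OCc9ccccc9)c2c(c1)O[C@H](c1ccc(OCc9ccccc9)c(OCc9ccccc9)c1)[C@@H](OCc9ccccc9)[C@@H]2c1c(OCc9ccccc9)cc(OCc9ccccc9)cc1O | intermediate
6 | 3,4,5-tris(benzyloxy)benzaldehyde | O=Cc1cc(OCc9ccccc9)c(OCc9ccccc9)c(OCc9ccccc9)c1 | starting material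
7 | triethyl phosphonoacetate | CCOC(=O)CP(=O)(OCC)OCC | starting material
8 | ethyl (E)-3-[3,4,5-tris(benzyloxy)phenyl]acrylate | CCOC(=O)/C=C/c1cc(OCc9ccccc9)c(OCc9ccccc9)c(OCc9ccccc9)c1 | intermediate
9 | (E)-3-[3,4,5-tris(benzyloxy)phenyl]prop-2-en-1-ol | OC/C=C/c1cc(OCc9ccccc9)c(OCc9ccccc9)c(OCc9ccccc9)c1 | intermediate
10 | [(2S,3S)-3-[3,4,5-tris(benzyloxy)phenyl]oxiran-2-yl]methanol | OC[C@@H]1O[C@H]1c1cc(OCc9ccccc9)c(OCc9ccccc9)c(OCc9ccccc9)c1 | intermediate
11 | (2S,3R)-3-aryloxy-3-[3,4,5-tris(benzyloxy)phenyl]propane-1,2-diol (aryloxy from 5) | c9ccccc9COc1cc(OCc9ccccc9)c2c(c1)O[C@H](c1ccc(OCc9ccccc9)c(OCc9ccccc9)c1)[C@@H](OCc9ccccc9)[C@@H]2c1c(OCc9ccccc9)cc(OCc9ccccc9)cc1O[C@H](c1cc(OCc9ccccc9)c(OCc9ccccc9)c(OCc9ccccc9)c1)[C@@H](O)CO | intermediate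
12 | 1-O-TBDPS ether of 11 | c9ccccc9COc1cc(OCc9ccccc9)c2c(c1)O[C@H](c1ccc(OCc9ccccc9)c(OCc9ccccc9)c1)[C@@H](OCc9ccccc9)[C@@H]2c1c(OCc9ccccc9)cc(OCc9ccccc9)cc1O[C@H](c1cc(OCc9ccccc9)c(OCc9ccccc9)c(OCc9ccccc9)c1)[C@@H](O)CO[Si](c1ccccc1)(c1ccccc1)C(C)(C)C | intermediate
13 | 2-O-benzyl-1-O-TBDPS ether of 11 | c9ccccc9COc1cc(OCc9ccccc9)c2c(c1)O[C@H](c1ccc(OCc9ccccc9)c(OCc9ccccc9)c1)[C@@H](OCc9ccccc9)[C@@H]2c1c(OCc9ccccc9)cc(OCc9ccccc9)cc1O[C@H](c1cc(OCc9ccccc9)c(OCc9ccccc9)c(OCc9ccccc9)c1)[C@@H](OCc9ccccc9)CO[Si](c1ccccc1)(c1ccccc1)C(C)(C)C | intermediate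
14 | (2S,3R)-2-(benzyloxy)-3-aryloxy-3-[3,4,5-tris(benzyloxy)phenyl]propan-1-ol | c9ccccc9COc1cc(OCc9ccccc9)c2c(c1)O[C@H](c1ccc(OCc9ccccc9)c(OCc9ccccc9)c1)[C@@H](OCc9ccccc9)[C@@H]2c1c(OCc9ccccc9)cc(OCc9ccccc9)cc1O[C@H](c1cc(OCc9ccccc9)c(OCc9ccccc9)c(OCc9ccccc9)c1)[C@@H](OCc9ccccc9)CO | intermediate
15 | (2R,3R)-2-(benzyloxy)-3-aryloxy-3-[3,4,5-tris(benzyloxy)phenyl]propanal | c9ccccc9COc1cc(OCc9ccccc9)c2c(c1)O[C@H](c1ccc(OCc9ccccc9)c(OCc9ccccc9)c1)[C@@H](OCc9ccccc9)[C@@H]2c1c(OCc9ccccc9)cc(OCc9ccccc9)cc1O[C@H](c1cc(OCc9ccccc9)c(OCc9ccccc9)c(OCc9ccccc9)c1)[C@@H](OCc9ccccc9)C=O | intermediate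
16 | (+)-gallocatechin, (2R,3S) | Oc1cc(O)c2c(c1)O[C@H](c1cc(O)c(O)c(O)c1)[C@@H](O)C2 | starting material
17 | 3,5,7,3',4',5'-hexa-O-benzyl-(+)-gallocatechin | c9ccccc9COc1cc(OCc9ccccc9)c2c(c1)O[C@H](c1cc(OCc9ccccc9)c(OCc9ccccc9)c(OCc9ccccc9)c1)[C@@H](OCc9ccccc9)C2 | intermediate
18 | 8-bromo-hexa-O-benzylgallocatechin | c9ccccc9COc1cc(OCc9ccccc9)c2c(c1Br)O[C@H](c1cc(OCc9ccccc9)c(OCc9ccccc9)c(OCc9ccccc9)c1)[C@@H](OCc9ccccc9)C2 | intermediate
19 | 8-lithio-hexa-O-benzylgallocatechin | [Li]c1c(OCc9ccccc9)cc(OCc9ccccc9)c2c1O[C@H](c1cc(OCc9ccccc9)c(OCc9ccccc9)c(OCc9ccccc9)c1)[C@@H](OCc9ccccc9)C2 | intermediate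
20 | carbinol: (2S,3R)-2-(benzyloxy)-3-aryloxy-3-[3,4,5-tris(benzyloxy)phenyl]-1-(hexa-O-benzylgallocatechin-8-yl)propan-1-ol (C1 epimers) | c9ccccc9COc1cc(OCc9ccccc9)c2c(c1)O[C@H](c1ccc(OCc9ccccc9)c(OCc9ccccc9)c1)[C@@H](OCc9ccccc9)[C@@H]2c1c(OCc9ccccc9)cc(OCc9ccccc9)cc1O[C@H](c1cc(OCc9ccccc9)c(OCc9ccccc9)c(OCc9ccccc9)c1)[C@@H](OCc9ccccc9)C(O)c1c(OCc9ccccc9)cc(OCc9ccccc9)c2c1O[C@H](c1cc(OCc9ccccc9)c(OCc9ccccc9)c(OCc9ccccc9)c1)[C@@H](OCc9ccccc9)C2 | intermediate
21 | heptadeca-O-benzyl derivative of the target | c9ccccc9COc1cc(OCc9ccccc9)c2c(c1)O[C@H](c1ccc(OCc9ccccc9)c(OCc9ccccc9)c1)[C@@H](OCc9ccccc9)[C@@H]2c1c(OCc9ccccc9)cc(OCc9ccccc9)c2c1O[C@H](c1cc(OCc9ccccc9)c(OCc9ccccc9)c(OCc9ccccc9)c1)[C@@H](OCc9ccccc9)[C@@H]2c1c(OCc9ccccc9)cc(OCc9ccccc9)c2c1O[C@H](c1cc(OCc9ccccc9)c(OCc9ccccc9)c(OCc9ccccc9)c1)[C@@H](OCc9ccccc9)C2 | intermediate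
22 | target; each unit (2R,3S), both interflavan bonds 3,4-trans | Oc1cc(O)c2c(c1)O[C@H](c1ccc(O)c(O)c1)[C@@H](O)[C@@H]2c1c(O)cc(O)c2c1O[C@H](c1cc(O)c(O)c(O)c1)[C@@H](O)[C@@H]2c1c(O)cc(O)c2c1O[C@H](c1cc(O)c(O)c(O)c1)[C@@H](O)C2 | target

**Step count and risks**

Total step count: 16. Longest linear sequence: 11 steps (4, 5, 6, 7, 8, 9, 10, 11, 14, 15, 16; the branch through 1, 2, 3 is equally long).

Steps most likely to fail:

1. Step 15. The closure may occur on the wrong face of the cation (3,4-cis), or the cation may be diverted by proton loss or by ionisation of the O1–C2 ether before the C–C bond forms. The fallback sets out from aldehyde 15 and reverses the order of the two bond formations at C4. Treatment of 15 with MgBr2·OEt2 in CH2Cl2 at −78 °C should bring about chelation-assisted intramolecular Friedel–Crafts hydroxyalkylation by C4a, giving the perbenzylated catechin-(4α→8)-gallocatechin-4-ol F1, a protected flavan-3,4-diol, as C4 epimers. Ionisation of this alcohol with TMSOTf at −78 °C in the presence of excess 17 is the established flavan-4-yl cation/arene coupling. Attack by C8 of 17, anti to the 3-benzyloxy group, should give 21, where the fallback rejoins the route.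

2. Step 7. Base-induced Payne migration of the epoxide with attack at C1, hydrolysis of the electron-rich epoxide, or slow attack by the ortho-hindered phenoxide may erode the yield or the regiochemistry. The fallback sets out from aldehyde 6 and replaces epoxide opening by an aldol/Mitsunobu sequence. A boron-mediated Evans syn-aldol reaction of 6 with (R)-4-benzyl-3-(benzyloxyacetyl)oxazolidin-2-one (Bu2BOTf, i-Pr2NEt, CH2Cl2, −78 → 0 °C) should give the (2R,3S)-syn aldol adduct F2. Reductive removal of the auxiliary with LiBH4 should give (1S,2S)-2-(benzyloxy)-1-[3,4,5-tris(benzyloxy)phenyl]propane-1,3-diol F3. Selective silylation (TBDPSCl, imidazole) should give the primary TBDPS ether F4. Mitsunobu etherification of the benzylic alcohol with phenol 5 (PPh3, DIAD, toluene, 0 °C → rt) proceeds with inversion and should give 13, where the fallback rejoins the route.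

3. Step 3. The cation may attack the ring position para to the phenol OH (between the two benzyloxy groups), alkylate on oxygen, or alkylate the product a second time. The fallback sets out from phenol 4 and blocks the para position. Silylation (TIPSCl, imidazole) should give (3,5-bis(benzyloxy)phenoxy)triisopropylsilane F5. NBS should then brominate the position remote from the bulky silyloxy group, giving the 4-bromo silyl ether F6. TBAF should release 4-bromo-3,5-bis(benzyloxy)phenol F7. Coupling of this phenol with 3 under the TMSOTf conditions can then occur only ortho to the OH and should give the bromo analogue of 5, F8. Bromine–lithium exchange (n-BuLi, 2.2 equiv, THF, −78 °C) and a methanol quench should give 5, where the fallback rejoins the route.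

**Further compounds**

F1 | step 15 | perbenzylated catechin-(4α→8)-gallocatechin-4-ol (C4 epimers of the lower unit) | c9ccccc9COc1cc(OCc9ccccc9)c2c(c1)O[C@H](c1ccc(OCc9ccccc9)c(OCc9ccccc9)c1)[C@@H](OCc9ccccc9)[C@@H]2c1c(OCc9ccccc9)cc(OCc9ccccc9)c2c1O[C@H](c1cc(OCc9ccccc9)c(OCc9ccccc9)c(OCc9ccccc9)c1)[C@@H](OCc9ccccc9)C2O
F2 | step 7 | (R)-4-benzyl-3-[(2R,3S)-2-(benzyloxy)-3-hydroxy-3-[3,4,5-tris(benzyloxy)phenyl]propanoyl]oxazolidin-2-one | O[C@@H](c1cc(OCc9ccccc9)c(OCc9ccccc9)c(OCc9ccccc9)c1)[C@@H](OCc9ccccc9)C(=O)N1C(=O)OC[C@H]1Cc1ccccc1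
F3 | step 7 | (1S,2S)-2-(benzyloxy)-1-[3,4,5-tris(benzyloxy)phenyl]propane-1,3-diol | O[C@@H](c1cc(OCc9ccccc9)c(OCc9ccccc9)c(OCc9ccccc9)c1)[C@@H](OCc9ccccc9)CO
F4 | step 7 | (1S,2S)-2-(benzyloxy)-3-(tert-butyldiphenylsilyloxy)-1-[3,4,5-tris(benzyloxy)phenyl]propan-1-ol | O[C@@H](c1cc(OCc9ccccc9)c(OCc9ccccc9)c(OCc9ccccc9)c1)[C@@H](OCc9ccccc9)CO[Si](c1ccccc1)(c1ccccc1)C(C)(C)C
F5 | step 3 | (3,5-bis(benzyloxy)phenoxy)triisopropylsilane | CC(C)[Si](C(C)C)(C(C)C)Oc1cc(OCc9ccccc9)cc(OCc9ccccc9)c1
F6 | step 3 | (4-bromo-3,5-bis(benzyloxy)phenoxy)triisopropylsilane | CC(C)[Si](C(C)C)(C(C)C)Oc1cc(OCc9ccccc9)c(Br)c(OCc9ccccc9)c1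
F7 | step 3 | 4-bromo-3,5-bis(benzyloxy)phenol | Oc1cc(OCc9ccccc9)c(Br)c(OCc9ccccc9)c1
F8 | step 3 | 4-bromo-2-[(2R,3S,4α)-penta-O-benzylcatechin-4-yl]-3,5-bis(benzyloxy)phenol | c9ccccc9COc1cc(OCc9ccccc9)c2c(c1)O[C@H](c1ccc(OCc9ccccc9)c(OCc9ccccc9)c1)[C@@H](OCc9ccccc9)[C@@H]2c1c(OCc9ccccc9)c(Br)c(OCc9ccccc9)cc1O
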